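| flask | substrate | coupling partner | other conformer | temperature | remark | time |
|---|---|---|---|---|---|---|
| theta | 0.25 M | 1.25 M | 0.25 M | 0 °C | the very flask that is asked about, followed so far |  |
| gamma | 0.25 M | 1.25 M | 0.38 M | −5 °C | run made earlier |  |
| flask | 0.25 M | 1.25 M | 0.250 M | 0 °C |  | 6.0 h |

- theta (time / min: target / %): 25.0: 27; 80.0: 34; 120: 35; 180: 35; 300: 36
- gamma (time / min: target / %): 6.00: 10; 12.0: 13; 20.0: 17; 25.0: 22; 30.0: 20

(standard deviation of a reading: 1.5 percentage points)

1. target, in percent of the substrate and other conformer together first charged, at 6.0 h
2. what to do for the largest gain in target; "none" if nothing gains more than 2 percentage points (Wednesday's / Monday's / Thursday's / none)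
3. target present, with what was taken out counted in, in percent of the substrate and other conformer together first charged, after Wednesday's
4. target present, with what was taken out counted in, in percent of the substrate and other conformer together first charged, after Monday's

- Wednesday's: at 6.0 h raise the temperature by 20 K, then wait 12 h
- Monday's: at 6.0 h take out 90% of the target then present, then wait 12 h
- Thursday's: change nothing and wait 12 h more

1. Start with what barely moves. Call substrate and other conformer together the feed. If each feed molecule took one coupling partner, 60.0% of the coupling partner would still stay free. So freeze [coupling partner] at its charge. The feed is then the limiting reagent. The freeze is rough: [coupling partner] may fall by 40.0% of its charge, so treat the run-up below as an estimate.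

2. A first-order run-up closes its gap to the plateau by equal factors. In the theta run the last reading is 36%, and at 25.0 min the gap is 9 percentage points. That gives the halving time, 12.5 min, the time in which the gap to the plateau halves. It is a reading and carries the scatter.

3. By 6.0 h the theta flask has stood 28.8 halving times. Whatever relaxes at this pace has finished.

4. Extreme one: the plateau is exhaustion. The feed is gone, and no option gains anything. Extreme two: the plateau is a balance that holds target and feed at a fixed ratio. Remove 90% of the target and what stays in the flask resettles at that ratio, for a gain near 21 points.

5. The flat tail fits both. From 120 min to 300 min they rise 1 point, less than the scatter of 1.5 points. Exhaustion needs an unseen sink for the rest of the feed. A balance needs a target that falls back. The readings choose neither, so my call is a judgement: about 35.3% now, a lean towards extreme one, and Monday's as the open risk.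

6. The forecast differs on the choice. It gives 36%, picks Wednesday's with 55%, and puts Monday's at 38%, expecting warming to “release the locked pool”.

7. The flask gives 34.3%, and the best choice is none. Wednesday's ends at 34.3%, Monday's at 34.3%, Thursday's at 34.3%.

    substrate ⇌ other conformer (K = 1.10, k = 6.40 × 10⁻⁴ s⁻¹, Ea = 76.0 kJ mol⁻¹, ΔH = 5.00 kJ mol⁻¹)
    coupling partner + other conformer → isomer of the product (k = 0.00160 M⁻¹ s⁻¹, Ea = 54.0 kJ mol⁻¹)
    substrate + target → side product (k = 3.30 × 10⁻⁴ M⁻¹ s⁻¹, Ea = 55.0 kJ mol⁻¹)
    2 substrate → homo dimer (k = 5.90 × 10⁻⁴ M⁻¹ s⁻¹, Ea = 49.0 kJ mol⁻¹)
    substrate + coupling partner → target (k = 8.30 × 10⁻⁴ M⁻¹ s⁻¹, Ea = 55.0 kJ mol⁻¹)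
    (constants at 0 °C)

After 28.8 halving times of 12.5 min, this flask holds substrate 0% and other conformer 0%, beside 63% of its coupling partner. The feed went elsewhere: without the turning of coupling partner + other conformer into isomer of the product, this flask's target stands at 76.5% instead of 34.3%. Reckoned with the same halving time, a neighbour flask charged with 0.10 M of other conformer has also stood 28.8 halving times, and it holds substrate 0%, other conformer 0% and target 44.6%.

The earlier runs and the new flask were computed for an exercise; scatter was added.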